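The spiro dihydrofuran (O1, C2, C3, C3a, C8a) is traced back to a cyclopropane made of C2, C3 and C3a that carries the future C8a as a ketone. A Lewis-acid Cloke–Wilson ring expansion breaks the C2–C3a bond at the quaternary carbon and closes O1–C2, so the five-membered ring and the spiro centre arise in one operation. The step exploits the 1,3-dioxygen pattern C8a–O/C7=O of the 3-alkoxytropone, which makes C8a a latent diketone carbonyl. (S)-Carvone supplies C3′ and the other three centres are relayed from it. The tropone is annulated afterwards onto the resulting vinylogous ester by dianion aldol addition and Knoevenagel condensation.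

Key step: step 11

Remark on locants: in every compound the atoms are named as in the target, cyclohepta[b]furan part O1, C2 (spiro), C3, C3a, C4–C8, C8a, and cyclohexane part C1′ (= C2), C2′ (quaternary), C3′, C6′.

Step 1
Reactants: 1 (S)-(+)-carvone
Product: 2 (S)-5-(2-hydroxypropan-2-yl)-2-methylcyclohex-2-en-1-one
Conditions: 50% aq. H2SO4, 0 °C
Reagents that add atoms: water, O
Why: Acid-catalysed Markovnikov hydration of the isopropenyl group through its tertiary cation should give the tertiary alcohol, the O-protonated enone being inert and the C3′ centre untouched.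

Step 2
Reactants: 2 (S)-5-(2-hydroxypropan-2-yl)-2-methylcyclohex-2-en-1-one
Product: 3 (S)-2-methyl-5-[2-(triethylsilyloxy)propan-2-yl]cyclohex-2-en-1-one
Conditions: Et3SiOTf, 2,6-lutidine, CH2Cl2, −78 → 0 °C
Reagents that add atoms: triethylsilyl triflate, CC[Si](CC)(CC)OS(=O)(=O)C(F)(F)F
Why: Silylation of a hindered tertiary alcohol with a silyl triflate; the ether later blocks O–H insertion, hemiketal formation with the C1′ ketone and capture of the C2 cation.

Step 3
Reactants: 3 (S)-2-methyl-5-[2-(triethylsilyloxy)propan-2-yl]cyclohex-2-en-1-one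
Product: 4 (5S,6R)-2,6-dimethyl-5-[2-(triethylsilyloxy)propan-2-yl]cyclohex-2-en-1-one
Conditions: LiN(i-Pr)2, THF, −78 °C; MeI, −78 → −20 °C
Reagents that add atoms: iodomethane, CI
Why: Kinetic α′-deprotonation gives the cross-conjugated enolate, which is methylated anti to the C3′ substituent (enolate alkylation); this centre is planarised again in step 4, so its configuration is immaterial.

Step 4
Reactants: 4 (5S,6R)-2,6-dimethyl-5-[2-(triethylsilyloxy)propan-2-yl]cyclohex-2-en-1-one
Product: 5 (5S,6R)-6-allyl-2,6-dimethyl-5-[2-(triethylsilyloxy)propan-2-yl]cyclohex-2-en-1-one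
Conditions: LiN(i-Pr)2, THF, −78 °C; allyl bromide, DMPU, −78 → 0 °C
Reagents that add atoms: allyl bromide, C=CCBr
Why: Enolate alkylation of the tetrasubstituted α′-enolate; allyl bromide should enter anti to the bulky C3′ substituent and so set the quaternary C2′ with the three-carbon chain trans and the methyl cis to it.

Step 5
Reactants: 5 (5S,6R)-6-allyl-2,6-dimethyl-5-[2-(triethylsilyloxy)propan-2-yl]cyclohex-2-en-1-one
Product: 7 (5S,6R)-6-(3-hydroxypropyl)-2,6-dimethyl-5-[2-(triethylsilyloxy)propan-2-yl]cyclohex-2-en-1-one, via alkyl(dicyclohexyl)borane 6 (not isolated)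
Conditions: Cy2BH, THF, 0 °C; then 30% H2O2, aq. NaOAc, 0 °C → rt
Reagents that add atoms: hydrogen peroxide, OO
Why: Anti-Markovnikov hydroboration–oxidation; the hindered dialkylborane should take only the monosubstituted alkene (the trisubstituted enone C=C and the carbonyl next to a quaternary carbon are slow), and acetate-buffered peroxide avoids enone epoxidation.

Step 6
Reactants: 7 (5S,6R)-6-(3-hydroxypropyl)-2,6-dimethyl-5-[2-(triethylsilyloxy)propan-2-yl]cyclohex-2-en-1-one
Product: 8 (5S,6R)-6-[3-(tert-butyldimethylsilyloxy)propyl]-2,6-dimethyl-5-[2-(triethylsilyloxy)propan-2-yl]cyclohex-2-en-1-one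
Conditions: t-BuMe2SiCl, imidazole, DMF, rt
Reagents that add atoms: tert-butyldimethylsilyl chloride, CC(C)(C)[Si](C)(C)Cl
Why: Standard silylation of the primary alcohol; the silyl ether is inert to carbenoids, dianions and Lewis acid and carries no acidic C–H, unlike an ester.

Step 7
Reactants: 8 (5S,6R)-6-[3-(tert-butyldimethylsilyloxy)propyl]-2,6-dimethyl-5-[2-(triethylsilyloxy)propan-2-yl]cyclohex-2-en-1-one
Product: 9 (2R,3S,6R)-2-[3-(tert-butyldimethylsilyloxy)propyl]-2,6-dimethyl-3-[2-(triethylsilyloxy)propan-2-yl]cyclohexan-1-one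
Conditions: H2 (1 atm), 5% Pd/C, EtOAc, rt
Reagents that add atoms: none
Why: Heterogeneous catalytic hydrogenation adds both hydrogens syn to the enone face opposite the silyloxy-isopropyl group and the cis C2′ methyl (the open face in either half-chair), which should set C6′ with its methyl cis to the C2′ methyl.

Step 8
Reactants: 9 (2R,3S,6R)-2-[3-(tert-butyldimethylsilyloxy)propyl]-2,6-dimethyl-3-[2-(triethylsilyloxy)propan-2-yl]cyclohexan-1-one
Product: 10 the 1-methylidene analogue of 9 (C=O replaced by C=CH2, ring stereocentres unchanged)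
Conditions: Zn, CH2Br2, TiCl4, THF/CH2Cl2, 0 °C → rt
Reagents that add atoms: dibromomethane, BrCBr
Why: Takai–Lombardo methylenation; the non-basic zinc/titanium methylene reagent olefinates hindered, enolisable ketones without epimerising the α-centre, so the C6′ configuration is kept and then fixed (no longer α to a carbonyl).

Step 9
Reactants: 10 the 1-methylidene analogue of 9
Product: 11 ethyl 4-[3-(tert-butyldimethylsilyloxy)propyl]-4,8-dimethyl-5-[2-(triethylsilyloxy)propan-2-yl]spiro[2.5]octane-1-carboxylate (ring centres as in 10, diastereomer mixture at the two new cyclopropane centres)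
Conditions: ethyl diazoacetate (slow addition, excess), Rh2(OAc)4 (cat.), CH2Cl2, rt
Reagents that add atoms: ethyl diazoacetate, CCOC(=O)C=[N+]=[N-]
Why: Rhodium-carbenoid cyclopropanation of the only alkene, the carbenoid bonding first to the exposed CH2 terminus; the two new centres (C2, C3a) form unselectively, which is harmless because step 11 erases C3a and re-forms C2.

Step 10
Reactants: 11 ethyl spiro[2.5]octane-1-carboxylate derivative, 12 methyl 3-oxopentanoate
Product: 13 methyl 4-methyl-3,5-dioxo-5-(spiro[2.5]octan-1-yl)pentanoate carrying the ring substituents of 11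
Conditions: 12, LiN(i-Pr)2 (2 equiv per 12), THF, −78 → 0 °C; then 11, 0 °C → rt; AcOH
Reagents that add atoms: none
Why: Claisen-type acylation of the β-keto ester dianion, which reacts at its γ-carbon (the CHMe terminus) with the only ester of 11 (the silyl ethers are inert); the product is a cyclopropyl 1,3-diketone.

Step 11
Reactants: 13 cyclopropyl diketo ester
Product: 15 methyl (4E)-4-[(5S,6R,7S,10R)-6-[3-(tert-butyldimethylsilyloxy)propyl]-6,10-dimethyl-7-[2-(triethylsilyloxy)propan-2-yl]-1-oxaspiro[4.5]decan-2-ylidene]-3-oxopentanoate, via endocyclic enol ether 14 (not isolated)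
Conditions: Sc(OTf)3 (10 mol %), CH2Cl2, 0 °C → rt
Reagents that add atoms: none
Why: Sc(OTf)3 chelates the 1,3-diketone, the activated cyclopropane bond C2–C3a breaks heterolytically at the quaternary carbon to a tertiary cation and a scandium enolate, and the enolate oxygen (future O1) collapses onto the cation. This is the Lewis-acid form of the Cloke–Wilson cyclopropyl ketone to 4,5-dihydrofuran rearrangement, driven by release of ring strain. The five-membered ring closes by O-alkylation within the 1,5-zwitterion, and the kinetic enol ether 14 then tautomerises to the conjugated alkylidene-tetrahydrofuran (vinylogous ester) 15. The spiro centre C2 is set by substrate control: oxygen should add anti to the two flanking methyl groups on C2′ and C6′, the only approach that keeps the C3′ substituent and CH2-3 equatorial, so O1 ends trans to both methyls. Both cyclopropane diastereomers converge on the same cation. The step needs cleavage of the bond to the quaternary carbon (tertiary, not primary, cation) and O-closure over C-closure or proton loss; C-attack would join two quaternary carbons and collapse of the contact ion pair should outrun elimination.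

Step 12
Reactants: 16 methyl 2,2-dimethoxypropanoate
Product: 17 2,2-dimethoxypropanal
Conditions: i-Bu2AlH, CH2Cl2, −78 °C; Rochelle salt
Reagents that add atoms: none
Why: Half-reduction of an ester with i-Bu2AlH; the α-alkoxy-chelated tetrahedral aluminate is stable at −78 °C and should release the non-enolisable aldehyde only on work-up.

Step 13
Reactants: 15 alkylidene-tetrahydrofuran keto ester, 17 2,2-dimethoxypropanal
Product: 18 the C3a-(1-hydroxy-2,2-dimethoxypropyl) derivative of 15 (diastereomer mixture at C3a and the carbinol carbon)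
Conditions: LiN(i-Pr)2 (2.2 equiv), THF, −78 °C; then 17, −78 °C; AcOH
Reagents that add atoms: none
Why: Vinylogous aldol addition of a β-keto ester dianion: the second deprotonation occurs at the ring CH2 (C3a, conjugated to the ketone through C8a=C8) and this more basic terminus adds to the aldehyde; both new centres become sp2 in step 14.

Step 14
Reactants: 18 aldol adduct
Product: 20 methyl (2S,2′R,3′S,6′R)-2′-[3-(tert-butyldimethylsilyloxy)propyl]-2′,5,6′,8-tetramethyl-7-oxo-3′-[2-(triethylsilyloxy)propan-2-yl]-3H,7H-spiro[cyclohepta[b]furan-2,1′-cyclohexane]-6-carboxylate, via hydroxy methyl ketone 19 (not isolated)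
Conditions: PPTS, acetone/H2O, rt; then DBU, toluene, 50 °C
Reagents that add atoms: none
Why: Ketal hydrolysis frees the methyl ketone, intramolecular Knoevenagel condensation of the keto ester CH2 (C6) with it closes the seven-membered ring (C5–C6), and β-elimination of the C4 hydroxyl completes the tropone, aromatisation driving both dehydrations.

Step 15
Reactants: 20 bis-silyl ether of the tropone
Product: 21 methyl (2S,2′R,3′S,6′R)-3′-(2-hydroxypropan-2-yl)-2′-(3-hydroxypropyl)-2′,5,6′,8-tetramethyl-7-oxo-3H,7H-spiro[cyclohepta[b]furan-2,1′-cyclohexane]-6-carboxylate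
Conditions: HF·pyridine, pyridine, THF, 0 °C → rt
Reagents that add atoms: none
Why: Fluoride-mediated desilylation of both silyl ethers under buffered, non-aqueous conditions that should spare the tertiary-alkyl vinylogous ester and the methyl ester.

Step 16
Reactants: 21 diol
Product: 22 3-[(2S,2′R,3′S,6′R)-3′-(2-hydroxypropan-2-yl)-6-(methoxycarbonyl)-2′,5,6′,8-tetramethyl-7-oxo-3H,7H-spiro[cyclohepta[b]furan-2,1′-cyclohexan]-2′-yl]propanoic acid
Conditions: TEMPO (cat.), PhI(OAc)2, MeCN/pH 7 buffer, rt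
Reagents that add atoms: water, O
Why: Oxoammonium (TEMPO/PhI(OAc)2) oxidation of the primary alcohol through the aldehyde hydrate to the acid; the tertiary alcohol cannot be oxidised and the tropone ester is not touched.

Compound list
1 | (S)-(+)-carvone | O=C1C(C)=CC[C@H](C(C)=C)C1 | starting material
2 | (S)-5-(2-hydroxypropan-2-yl)-2-methylcyclohex-2-en-1-one | O=C1C(C)=CC[C@H](C(C)(C)O)C1 | intermediate
3 | (S)-2-methyl-5-[2-(triethylsilyloxy)propan-2-yl]cyclohex-2-en-1-one | O=C1C(C)=CC[C@H](C(C)(C)O[Si](CC)(CC)CC)C1 | intermediate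
4 | (5S,6R)-2,6-dimethyl-5-[2-(triethylsilyloxy)propan-2-yl]cyclohex-2-en-1-one | O=C1C(C)=CC[C@H](C(C)(C)O[Si](CC)(CC)CC)[C@H]1C | intermediate
5 | (5S,6R)-6-allyl-2,6-dimethyl-5-[2-(triethylsilyloxy)propan-2-yl]cyclohex-2-en-1-one | O=C1C(C)=CC[C@H](C(C)(C)O[Si](CC)(CC)CC)[C@@]1(C)CC=C | intermediate
6 | B-(3-substituted propyl)dicyclohexylborane formed from 5 | O=C1C(C)=CC[C@H](C(C)(C)O[Si](CC)(CC)CC)[C@@]1(C)CCCB(C2CCCCC2)C2CCCCC2 | intermediate
7 | (5S,6R)-6-(3-hydroxypropyl)-2,6-dimethyl-5-[2-(triethylsilyloxy)propan-2-yl]cyclohex-2-en-1-one | O=C1C(C)=CC[C@H](C(C)(C)O[Si](CC)(CC)CC)[C@@]1(C)CCCO | intermediate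
8 | (5S,6R)-6-[3-(tert-butyldimethylsilyloxy)propyl]-2,6-dimethyl-5-[2-(triethylsilyloxy)propan-2-yl]cyclohex-2-en-1-one | O=C1C(C)=CC[C@H](C(C)(C)O[Si](CC)(CC)CC)[C@@]1(C)CCCO[Si](C)(C)C(C)(C)C | intermediate
9 | (2R,3S,6R)-2-[3-(tert-butyldimethylsilyloxy)propyl]-2,6-dimethyl-3-[2-(triethylsilyloxy)propan-2-yl]cyclohexan-1-one (all three ring substituents other than the silyloxypropyl chain on one face) | O=C1[C@H](C)CC[C@H](C(C)(C)O[Si](CC)(CC)CC)[C@@]1(C)CCCO[Si](C)(C)C(C)(C)C | intermediate
10 | 1-methylidene analogue of 9 (exocyclic C=CH2 in place of C=O) | C=C1[C@H](C)CC[C@H](C(C)(C)O[Si](CC)(CC)CC)[C@@]1(C)CCCO[Si](C)(C)C(C)(C)C | intermediate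
11 | ethyl 4-[3-(tert-butyldimethylsilyloxy)propyl]-4,8-dimethyl-5-[2-(triethylsilyloxy)propan-2-yl]spiro[2.5]octane-1-carboxylate, diastereomer mixture at C1 and the spiro carbon | CCOC(=O)C1CC12[C@H](C)CC[C@H](C(C)(C)O[Si](CC)(CC)CC)[C@@]2(C)CCCO[Si](C)(C)C(C)(C)C | intermediate
12 | methyl 3-oxopentanoate | CCC(=O)CC(=O)OC | starting material
13 | methyl 4-methyl-3,5-dioxo-5-(spiro[2.5]octan-1-yl)pentanoate with the ring substituents of 11 | COC(=O)CC(=O)C(C)C(=O)C1CC12[C@H](C)CC[C@H](C(C)(C)O[Si](CC)(CC)CC)[C@@]2(C)CCCO[Si](C)(C)C(C)(C)C | intermediate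
14 | methyl 4-[(5S,6R,7S,10R)-6-[3-(tert-butyldimethylsilyloxy)propyl]-6,10-dimethyl-7-[2-(triethylsilyloxy)propan-2-yl]-1-oxaspiro[4.5]dec-2-en-2-yl]-3-oxopentanoate | COC(=O)CC(=O)C(C)C1=CC[C@]2(O1)[C@H](C)CC[C@H](C(C)(C)O[Si](CC)(CC)CC)[C@@]2(C)CCCO[Si](C)(C)C(C)(C)C | intermediate
15 | methyl (4E)-4-[(5S,6R,7S,10R)-6-[3-(tert-butyldimethylsilyloxy)propyl]-6,10-dimethyl-7-[2-(triethylsilyloxy)propan-2-yl]-1-oxaspiro[4.5]decan-2-ylidene]-3-oxopentanoate | COC(=O)CC(=O)/C(C)=C1\CC[C@]2(O1)[C@H](C)CC[C@H](C(C)(C)O[Si](CC)(CC)CC)[C@@]2(C)CCCO[Si](C)(C)C(C)(C)C | intermediate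
16 | methyl 2,2-dimethoxypropanoate | COC(=O)C(C)(OC)OC | starting material
17 | 2,2-dimethoxypropanal | O=CC(C)(OC)OC | intermediate
18 | 15 bearing a 1-hydroxy-2,2-dimethoxypropyl group on the ring CH2 next to the enol-ether carbon | COC(=O)CC(=O)/C(C)=C1\C(C(O)C(C)(OC)OC)C[C@]2(O1)[C@H](C)CC[C@H](C(C)(C)O[Si](CC)(CC)CC)[C@@]2(C)CCCO[Si](C)(C)C(C)(C)C | intermediate
19 | 15 bearing a 1-hydroxy-2-oxopropyl group at the same position | COC(=O)CC(=O)/C(C)=C1\C(C(O)C(C)=O)C[C@]2(O1)[C@H](C)CC[C@H](C(C)(C)O[Si](CC)(CC)CC)[C@@]2(C)CCCO[Si](C)(C)C(C)(C)C | intermediate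
20 | methyl (2S,2′R,3′S,6′R)-2′-[3-(tert-butyldimethylsilyloxy)propyl]-2′,5,6′,8-tetramethyl-7-oxo-3′-[2-(triethylsilyloxy)propan-2-yl]-3H,7H-spiro[cyclohepta[b]furan-2,1′-cyclohexane]-6-carboxylate | COC(=O)c1c(C)cc2c(c(C)c1=O)O[C@@]1(C2)[C@H](C)CC[C@H](C(C)(C)O[Si](CC)(CC)CC)[C@@]1(C)CCCO[Si](C)(C)C(C)(C)C | intermediate
21 | methyl (2S,2′R,3′S,6′R)-3′-(2-hydroxypropan-2-yl)-2′-(3-hydroxypropyl)-2′,5,6′,8-tetramethyl-7-oxo-3H,7H-spiro[cyclohepta[b]furan-2,1′-cyclohexane]-6-carboxylate | COC(=O)c1c(C)cc2c(c(C)c1=O)O[C@@]1(C2)[C@H](C)CC[C@H](C(C)(C)O)[C@@]1(C)CCCO | intermediate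
22 | 3-[(2S,2′R,3′S,6′R)-3′-(2-hydroxypropan-2-yl)-6-(methoxycarbonyl)-2′,5,6′,8-tetramethyl-7-oxo-3H,7H-spiro[cyclohepta[b]furan-2,1′-cyclohexan]-2′-yl]propanoic acid | COC(=O)c1c(C)cc2c(c(C)c1=O)O[C@@]1(C2)[C@H](C)CC[C@H](C(C)(C)O)[C@@]1(C)CCC(=O)O | target

Total step count: 16. Longest linear sequence: 15 steps (steps 1–11 and 13–16 from 1; step 12 is a one-step side branch).

Steps most likely to fail

Step 11 (key step). The tertiary cation may lose a proton or undergo a hydride shift instead of closing on oxygen, or the diketo ester may lactonise to a pyranone before the cyclopropane opens. The fallback sets out from 11. Saponification (LiOH, THF/MeOH/H2O, 50 °C) gives the cyclopropanecarboxylic acid F1. BF3·OEt2 in CH2Cl2 at 0 °C expands it to the spiro γ-lactone F2 by the acid-induced cyclopropanecarboxylic acid to γ-butyrolactone rearrangement, in which the carboxyl oxygen closes on the same cation and no enolisable diketo ester is present. The dianion of 12 (LiN(i-Pr)2, THF, −78 → 0 °C) adds to the lactone carbonyl to give the ring-opened hydroxy diketo ester F3. PPTS in toluene at 60 °C closes F3 by cyclodehydration, and the fallback comes back to the route at 15.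

Step 14. Retro-aldol loss of the hydroxy-ketone arm, or elimination to an enone that cannot reach the keto ester, may outrun closure of the seven-membered ring. The fallback sets out from 15. Its dianion (LiN(i-Pr)2, THF, −78 °C) is alkylated at the ring CH2 with propargyl bromide to give the alkyne F6. Hydration (Ph3PAuNTf2 cat., MeOH/H2O, rt) gives the methyl ketone F7. Intramolecular Knoevenagel condensation (TiCl4, pyridine, THF, 0 °C) gives the 3a,4-dihydrotropone F8. Dehydrogenation with DDQ (benzene, 60 °C) aromatises F8, and the fallback comes back at 20.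

Step 7. Hydrogen may be delivered to the wrong enone face, or the axial α-methyl ketone may enolise on the catalyst or on work-up; either would erode the C6′ configuration. The fallback sets out from 8. Conjugate reduction with LiBH(s-Bu)3 (THF, −78 °C) and trapping of the enolate with N-(5-chloropyridin-2-yl)triflimide gives the enol triflate F4. Kumada coupling with Me3SiCH2MgCl (Pd(PPh3)4, Et2O, rt) gives the allylsilane F5. Protodesilylation with allylic transposition (CF3CO2H, CH2Cl2, −78 °C) delivers the proton to C6′ from the face away from the C2′ methyl and forms the exocyclic alkene in the same event. No epimerisable ketone is handled, and the fallback comes back at 10.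

Further compounds
F1 | step 11 | carboxylic acid of 11 (4-[3-(tert-butyldimethylsilyloxy)propyl]-4,8-dimethyl-5-[2-(triethylsilyloxy)propan-2-yl]spiro[2.5]octane-1-carboxylic acid) | OC(=O)C1CC12[C@H](C)CC[C@H](C(C)(C)O[Si](CC)(CC)CC)[C@@]2(C)CCCO[Si](C)(C)C(C)(C)C
F2 | step 11 | (5S,6R,7S,10R)-6-[3-(tert-butyldimethylsilyloxy)propyl]-6,10-dimethyl-7-[2-(triethylsilyloxy)propan-2-yl]-1-oxaspiro[4.5]decan-2-one | O=C1CC[C@]2(O1)[C@H](C)CC[C@H](C(C)(C)O[Si](CC)(CC)CC)[C@@]2(C)CCCO[Si](C)(C)C(C)(C)C
F3 | step 11 | methyl 7-(1-hydroxycyclohexyl)-4-methyl-3,5-dioxoheptanoate carrying the ring substituents of F2 | COC(=O)CC(=O)C(C)C(=O)CC[C@]1(O)[C@H](C)CC[C@H](C(C)(C)O[Si](CC)(CC)CC)[C@@]1(C)CCCO[Si](C)(C)C(C)(C)C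
F4 | step 7 | (5S,6R)-6-[3-(tert-butyldimethylsilyloxy)propyl]-2,6-dimethyl-5-[2-(triethylsilyloxy)propan-2-yl]cyclohex-1-en-1-yl triflate | FC(F)(F)S(=O)(=O)OC1=C(C)CC[C@H](C(C)(C)O[Si](CC)(CC)CC)[C@@]1(C)CCCO[Si](C)(C)C(C)(C)C
F5 | step 7 | allylsilane, the (trimethylsilyl)methyl analogue of F4 | C[Si](C)(C)CC1=C(C)CC[C@H](C(C)(C)O[Si](CC)(CC)CC)[C@@]1(C)CCCO[Si](C)(C)C(C)(C)C
F6 | step 14 | 15 bearing a prop-2-yn-1-yl group on the ring CH2 next to the enol-ether carbon | COC(=O)CC(=O)/C(C)=C1\C(CC#C)C[C@]2(O1)[C@H](C)CC[C@H](C(C)(C)O[Si](CC)(CC)CC)[C@@]2(C)CCCO[Si](C)(C)C(C)(C)C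
F7 | step 14 | 15 bearing a 2-oxopropyl group at the same position | COC(=O)CC(=O)/C(C)=C1\C(CC(C)=O)C[C@]2(O1)[C@H](C)CC[C@H](C(C)(C)O[Si](CC)(CC)CC)[C@@]2(C)CCCO[Si](C)(C)C(C)(C)C
F8 | step 14 | 3a,4-dihydro derivative of 20 | COC(=O)C1=C(C)CC2C[C@]3(OC2=C(C)C1=O)[C@H](C)CC[C@H](C(C)(C)O[Si](CC)(CC)CC)[C@@]3(C)CCCO[Si](C)(C)C(C)(C)C
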